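**Retrosynthetic overview**

- The strategy rests on ring B: its two oxygens sit para on C2' and C5', and its only carbon substituent is C1', bound to C2 of the chromone (rings A and C). This is the pattern a carbene benzannulation produces.
- Late operations: the C5 hydroxyl comes from the peri methyl ether (BCl3, chelation to the C4 carbonyl), the hydroquinone from the quinone, and the quinone from a 2'-hydroxy-5'-methoxyphenyl ring.
- Key disconnection: ring B is cut to 2-ethynyl-5,6,7,8-tetramethoxychromone, an alkenyl(methoxy)carbene Cr(CO)5 complex and one CO ligand; the bonds formed are C5'–C6', C1'–C2' and C2'–C3'.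
- The ethynylchromone comes from the chromone-2-carbaldehyde, this from the 2-methylchromone, and this from the o-hydroxyacetophenone and ethyl acetate.
- Ring order: ring A is purchased, ring C closes in step 2, ring B closes in step 6.

Key step: step 6

**Assumptions**

- 2'-Hydroxy-3',4',5',6'-tetramethoxyacetophenone is taken as a purchasable fine chemical.
- The unsubstituted complex (CO)5Cr=C(OMe)CH=CH2 polymerizes readily and is a poor benzannulation partner, so the carbene is used as its trans-β-trimethylsilyl derivative. The silyl group is traceless: it moves from C3' to the C2' oxygen during aromatization and is hydrolysed, so ring B comes out as the parent vinyl complex would give it.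

**Route**

Step 1
Reactants: 1 2'-hydroxy-3',4',5',6'-tetramethoxyacetophenone
Product: 2 1-(2-hydroxy-3,4,5,6-tetramethoxyphenyl)butane-1,3-dione
Conditions: NaH (3.5 equiv), EtOAc (5 equiv), THF, reflux; then aq. HCl to pH 3
Reagents that add atoms: ethyl acetate, CCOC(C)=O
Why: Crossed Claisen condensation in which the methyl ketone enolate of the sodium phenoxide is acetylated by ethyl acetate and the β-diketonate is the thermodynamic sink, the classical entry to 2-methylchromones.

Step 2
Reactants: 2 1-(2-hydroxy-3,4,5,6-tetramethoxyphenyl)butane-1,3-dione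
Product: 3 5,6,7,8-tetramethoxy-2-methyl-4H-chromen-4-one
Conditions: conc. H2SO4 (cat.), AcOH, rt
Reagents that add atoms: none
Why: Acid-catalysed cyclodehydration in which the phenol oxygen adds to the distal carbonyl and water is lost to close ring C, with catalytic acid at room temperature so that the peri methyl ether is kept.

Step 3
Reactants: 3 5,6,7,8-tetramethoxy-2-methyl-4H-chromen-4-one
Product: 4 5,6,7,8-tetramethoxy-4-oxo-4H-chromene-2-carbaldehyde
Conditions: SeO2 (1.5 equiv), xylene, 140 °C
Reagents that add atoms: selenium dioxide, O=[Se]=O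
Why: Riley oxidation of the C2 methyl group, which is vinylogously activated by the C4 carbonyl, a known conversion of 2-methylchromones into chromone-2-carbaldehydes.

Step 4
Reactants: 4 5,6,7,8-tetramethoxy-4-oxo-4H-chromene-2-carbaldehyde
Product: 5 2-ethynyl-5,6,7,8-tetramethoxy-4H-chromen-4-one
Conditions: (MeO)2P(O)CHN2 (1.2 equiv), KOtBu (1.2 equiv), THF, −78 °C (anion preformed, aldehyde added last) → rt
Reagents that add atoms: dimethyl (diazomethyl)phosphonate, COP(=O)(C=[N+]=[N-])OC
Why: Seyferth–Gilbert homologation of a non-enolizable aldehyde (olefination to the diazoalkene, loss of N2, 1,2-hydrogen shift of the alkylidene carbene), run aprotic and cold so that no alkoxide in methanol meets the electrophilic C2 of the chromone or the activated enyne.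

Step 5
Reactants: 6 (E)-(2-bromovinyl)trimethylsilane; 7 chromium hexacarbonyl, Cr(CO)6
Product: 10 pentacarbonyl{methoxy[(E)-2-(trimethylsilyl)ethenyl]carbene}chromium, (CO)5Cr=C(OMe)CH=CHSiMe3, via (E)-2-(trimethylsilyl)vinyllithium 8 (not isolated), via lithium acylchromate 9 (not isolated)
Conditions: t-BuLi (2.0 equiv), Et2O, −78 °C; Cr(CO)6, Et2O, −78 °C → rt; then Me3OBF4, CH2Cl2, 0 °C
Reagents that add atoms: trimethyloxonium tetrafluoroborate, C[O+](C)C.F[B-](F)(F)F
Why: Fischer carbene synthesis (bromine–lithium exchange with retention of the E geometry, addition of the vinyllithium to a CO ligand of Cr(CO)6, O-methylation of the acylchromate by the hard oxonium salt), with the β-silyl group blocking the Michael-type polymerization of the unsubstituted vinyl complex.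

Step 6
Reactants: 5 2-ethynyl-5,6,7,8-tetramethoxy-4H-chromen-4-one; 10 pentacarbonyl{methoxy[(E)-2-(trimethylsilyl)ethenyl]carbene}chromium
Product: 13 2-(2-hydroxy-5-methoxyphenyl)-5,6,7,8-tetramethoxy-4H-chromen-4-one, via Cr(CO)3-bound aryl silyl ether 11 (not isolated), via aryl trimethylsilyl ether 12 (not isolated)
Conditions: 10 (1.5 equiv), THF (0.05 M), 50 °C, Ar; then air, visible light, Et2O/MeCN, rt; then 1 M HCl, MeOH, rt
Reagents that add atoms: none
Why: Thermal loss of one CO from 10 opens a site on zerovalent chromium, the terminal alkyne of 5 inserts into the Cr=C bond with its CH end on the carbene carbon (C5'–C6'), a CO ligand inserts into the new chromium carbene to give a metal-bound dienylketene (C1'–C2'), and this closes onto the silyl-bearing vinyl carbon (C2'–C3'). The reaction type is the Dötz benzannulation of alkenyl(alkoxy)carbene chromium complexes with terminal alkynes, in its known variant with a trans-β-silyl alkenyl carbene. Ring B, the only ring formed, closes by thermal 6π electrocyclization of the dienylketene to a cyclohexa-2,4-dienone, which aromatizes by 1,3-shift of SiMe3 from C3' to the C2' oxygen; air and light then strip Cr(CO)3 from 11 and dilute acid cleaves the silyl ether 12. No stereocenter is formed. The step needs chemoselectivity for the alkyne over the C2–C3 alkene and the carbonyl of the chromone, which the unhindered terminal alkyne secures because its insertion runs at 50 °C, below the temperature at which such carbenes cyclopropanate electron-poor alkenes. It also needs the chromone next to the CO-derived carbon, which the steric preference of the larger alkyne substituent provides, and the other orientation would in any case give a p-methoxyphenol that step 7 turns into the same quinone.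

Step 7
Reactants: 13 2-(2-hydroxy-5-methoxyphenyl)-5,6,7,8-tetramethoxy-4H-chromen-4-one
Product: 14 2-(5,6,7,8-tetramethoxy-4-oxo-4H-chromen-2-yl)cyclohexa-2,5-diene-1,4-dione
Conditions: PhI(OAc)2 (1.1 equiv), MeCN/H2O (2:1), 0 °C
Reagents that add atoms: water, O
Why: Oxidative demethylation of a p-methoxyphenol by trivalent iodine (ligand exchange at the free C2' hydroxyl, attack of water at C5', loss of methanol from the hemiketal), and because the reagent needs a free phenol the fully methylated ring A is left alone.

Step 8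
Reactants: 14 2-(5,6,7,8-tetramethoxy-4-oxo-4H-chromen-2-yl)cyclohexa-2,5-diene-1,4-dione
Product: 15 2-(2,5-dihydroxyphenyl)-5,6,7,8-tetramethoxy-4H-chromen-4-one
Conditions: Na2S2O4 (3 equiv), EtOAc/H2O, rt, Ar
Reagents that add atoms: none
Why: Two-electron reduction of the quinone by dithionite, which does not touch the chromone enone or the aryl methyl ethers.

Step 9
Reactants: 15 2-(2,5-dihydroxyphenyl)-5,6,7,8-tetramethoxy-4H-chromen-4-one
Product: 16 5,2',5'-trihydroxy-6,7,8-trimethoxyflavone
Conditions: BCl3 (4 equiv, 1 M in CH2Cl2), CH2Cl2, −78 → 0 °C; then H2O/MeOH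
Reagents that add atoms: none
Why: Chelation-controlled demethylation in which boron bridges the C4 carbonyl and the peri C5 oxygen and chloride removes only that methyl group, the known selective 5-O-demethylation of polymethoxyflavones; the ring B hydroxyls are held as aryl borates and freed on work-up.

**Compound list**

1 | 2'-hydroxy-3',4',5',6'-tetramethoxyacetophenone | CC(=O)c1c(O)c(OC)c(OC)c(OC)c1OC | starting material
2 | 1-(2-hydroxy-3,4,5,6-tetramethoxyphenyl)butane-1,3-dione | CC(=O)CC(=O)c1c(O)c(OC)c(OC)c(OC)c1OC | intermediate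
3 | 5,6,7,8-tetramethoxy-2-methyl-4H-chromen-4-one | Cc1cc(=O)c2c(OC)c(OC)c(OC)c(OC)c2o1 | intermediate
4 | 5,6,7,8-tetramethoxy-4-oxo-4H-chromene-2-carbaldehyde | O=Cc1cc(=O)c2c(OC)c(OC)c(OC)c(OC)c2o1 | intermediate
5 | 2-ethynyl-5,6,7,8-tetramethoxy-4H-chromen-4-one | C#Cc1cc(=O)c2c(OC)c(OC)c(OC)c(OC)c2o1 | intermediate
6 | (E)-(2-bromovinyl)trimethylsilane | C[Si](C)(C)/C=C/Br | starting material
7 | chromium hexacarbonyl, Cr(CO)6 | O=C=[Cr](=C=O)(=C=O)(=C=O)(=C=O)=C=O | starting material
8 | (E)-2-(trimethylsilyl)vinyllithium | [Li]/C=C/[Si](C)(C)C | intermediate (not isolated)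
9 | lithium pentacarbonyl[(E)-3-(trimethylsilyl)acryloyl]chromate, Li[(CO)5CrC(O)CH=CHSiMe3] | [Li+].[O-]C(/C=C/[Si](C)(C)C)=[Cr](=C=O)(=C=O)(=C=O)(=C=O)=C=O | intermediate (not isolated)
10 | pentacarbonyl{methoxy[(E)-2-(trimethylsilyl)ethenyl]carbene}chromium, (CO)5Cr=C(OMe)CH=CHSiMe3 | COC(/C=C/[Si](C)(C)C)=[Cr](=C=O)(=C=O)(=C=O)(=C=O)=C=O | intermediate
11 | tricarbonyl(η6-arene)chromium complex of 12, Cr(CO)3 bound to ring B | COc1ccc(O[Si](C)(C)C)c(c1)-c1cc(=O)c2c(OC)c(OC)c(OC)c(OC)c2o1.[Cr].[C-]#[O+].[C-]#[O+].[C-]#[O+] | intermediate (not isolated)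
12 | 5,6,7,8-tetramethoxy-2-[5-methoxy-2-(trimethylsilyloxy)phenyl]-4H-chromen-4-one | COc1ccc(O[Si](C)(C)C)c(c1)-c1cc(=O)c2c(OC)c(OC)c(OC)c(OC)c2o1 | intermediate (not isolated)
13 | 2-(2-hydroxy-5-methoxyphenyl)-5,6,7,8-tetramethoxy-4H-chromen-4-one | COc1ccc(O)c(c1)-c1cc(=O)c2c(OC)c(OC)c(OC)c(OC)c2o1 | intermediate
14 | 2-(5,6,7,8-tetramethoxy-4-oxo-4H-chromen-2-yl)cyclohexa-2,5-diene-1,4-dione | O=C1C=CC(=O)C(=C1)-c1cc(=O)c2c(OC)c(OC)c(OC)c(OC)c2o1 | intermediate
15 | 2-(2,5-dihydroxyphenyl)-5,6,7,8-tetramethoxy-4H-chromen-4-one | Oc1ccc(O)c(c1)-c1cc(=O)c2c(OC)c(OC)c(OC)c(OC)c2o1 | intermediate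
16 | 5,2',5'-trihydroxy-6,7,8-trimethoxyflavone | COc1c(OC)c(O)c2c(=O)cc(-c3cc(O)ccc3O)oc2c1OC | target

**Step count**

Total steps: 9. Longest linear sequence: 8 steps (steps 1–4 and 6–9, from 1); the carbene branch is step 5.

**Steps most likely to fail**

Step 6. The alkyne of 5 is conjugated to an acceptor, so insertion may be slow. Decomposition of the carbene, oligomerization of the alkyne or cyclization without CO insertion could then outrun benzannulation. Aromatization by hydrogen shift instead of silyl shift would leave silicon on C3', which CF3CO2H would remove to give the same 13. Fallback: ring B is brought in intact, setting out from 1. Esterification with 2,5-bis(benzyloxy)benzoic acid (EDC·HCl, DMAP, CH2Cl2) should give 2-acetyl-3,4,5,6-tetramethoxyphenyl 2,5-bis(benzyloxy)benzoate F1. Baker–Venkataraman rearrangement (KOtBu, THF, rt) should give 1-[2,5-bis(benzyloxy)phenyl]-3-(2-hydroxy-3,4,5,6-tetramethoxyphenyl)propane-1,3-dione F2. Cyclodehydration (cat. H2SO4, AcOH) should give 2-[2,5-bis(benzyloxy)phenyl]-5,6,7,8-tetramethoxy-4H-chromen-4-one F3. Hydrogenolysis (H2, Pd/C, EtOAc/MeOH) should give 15, where the route is rejoined before step 9.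

Step 4. The phosphonate anion or tert-butoxide may add to C2 of the chromone and open ring C, or a nucleophile may add in conjugate fashion to the activated enyne product. Fallback: olefination and elimination in place of the diazo homologation, setting out from 4. CBr4/PPh3 (CH2Cl2, 0 °C) should give 2-(2,2-dibromoethenyl)-5,6,7,8-tetramethoxy-4H-chromen-4-one F4. Hydrogenolysis with Bu3SnH and catalytic Pd(PPh3)4 (toluene, rt) should remove the bromine trans to the chromone and give 2-[(Z)-2-bromoethenyl]-5,6,7,8-tetramethoxy-4H-chromen-4-one F5. Anti elimination of HBr with Bu4NF·3H2O in DMF should give 5, where the route is rejoined before step 6.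

Step 3. Over-oxidation to the carboxylic acid, incomplete conversion and carry-over of colloidal selenium may spoil the aldehyde. Fallback: enamine cleavage, setting out from 3. Condensation of the vinylogous methyl group with Me2NCH(OMe)2 (DMF, 120 °C) should give 2-[(E)-2-(dimethylamino)ethenyl]-5,6,7,8-tetramethoxy-4H-chromen-4-one F6. Cleavage of the enamine double bond with NaIO4 (THF/H2O, rt) should give 4, where the route is rejoined before step 4.

**Further compounds**

F1 | step 6 | 2-acetyl-3,4,5,6-tetramethoxyphenyl 2,5-bis(benzyloxy)benzoate | CC(=O)c1c(OC(=O)c2cc(OCc3ccccc3)ccc2OCc2ccccc2)c(OC)c(OC)c(OC)c1OC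
F2 | step 6 | 1-[2,5-bis(benzyloxy)phenyl]-3-(2-hydroxy-3,4,5,6-tetramethoxyphenyl)propane-1,3-dione | O=C(CC(=O)c1c(O)c(OC)c(OC)c(OC)c1OC)c1cc(OCc2ccccc2)ccc1OCc1ccccc1
F3 | step 6 | 2-[2,5-bis(benzyloxy)phenyl]-5,6,7,8-tetramethoxy-4H-chromen-4-one | COc1c(OC)c(OC)c2c(=O)cc(-c3cc(OCc4ccccc4)ccc3OCc3ccccc3)oc2c1OC
F4 | step 4 | 2-(2,2-dibromoethenyl)-5,6,7,8-tetramethoxy-4H-chromen-4-one | BrC(Br)=Cc1cc(=O)c2c(OC)c(OC)c(OC)c(OC)c2o1
F5 | step 4 | 2-[(Z)-2-bromoethenyl]-5,6,7,8-tetramethoxy-4H-chromen-4-one | Br/C=C\c1cc(=O)c2c(OC)c(OC)c(OC)c(OC)c2o1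
F6 | step 3 | 2-[(E)-2-(dimethylamino)ethenyl]-5,6,7,8-tetramethoxy-4H-chromen-4-one | CN(C)/C=C/c1cc(=O)c2c(OC)c(OC)c(OC)c(OC)c2o1
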